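**Retrosynthetic overview**

1. The plan rests on ring C of the target, the 2,3-dimethylchroman-4-one ring (O1, C2, C3, C4, C4a, C8a): the C4 ketone sits between arene carbon C4a and the methyl-bearing C3, beside the ether stereocentre C2. The C3–C4 bond is therefore cut back to an aryl aldehyde whose C–H is added across the terminal alkene of an (S)-but-3-en-2-yl aryl ether by carbene catalysis.
2. Until the last step the hexanoic acid chain is tied to the neighbouring phenol oxygen as a six-membered aryl lactone (a 4-propylchroman-2-one); saponification then frees the C5 hydroxyl and the acid together.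
3. The arene is substituted without regiochemical choices: Pechmann coumarin from phloroglucinol, silylation of the more reactive 7-OH, Claisen shift of the 5-O-allyl group to its only free ortho carbon (C6, made prenyl later by cross-metathesis), and formylation at the one ring C–H that remains (C8).
4. Stereocentres: the benzylic carbon by asymmetric CuH 1,4-reduction of the coumarin, the ether carbon from (R)-but-3-en-2-ol by Mitsunobu inversion, and C3 of ring C by base equilibration to the trans isomer.
5. Ring order: arene (purchased), lactone ring (step 1, saturated in step 6), ring C (step 10); the lactone ring is opened in step 11.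

Key step: step 10

Assumption: the sense of hydride delivery in step 6 follows the ligand antipode and cannot be assigned in advance with certainty for this 4-alkyl-5-alkoxycoumarin; (S)-DTBM-SEGPHOS is written, and (R)-DTBM-SEGPHOS is to be used if a first run gives the (S)-lactone.

Remark: locants of compounds 3–13 follow coumarin (chroman-2-one) numbering; ring C locants follow chroman-4-one numbering.

**Route**

Step 1
Reactants: 1 phloroglucinol, 2 ethyl 3-oxohexanoate
Product: 3 5,7-dihydroxy-4-propyl-2H-chromen-2-one
Conditions: conc. H2SO4, 0 °C to rt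
Reagents that add atoms: none
Why: Pechmann condensation, in which acid-promoted transesterification, attack of the ketone on the activated triol and dehydration give the 4-propylcoumarin, and the three equivalent ring positions of phloroglucinol allow only one product.

Step 2
Reactants: 3 5,7-dihydroxy-4-propyl-2H-chromen-2-one
Product: 4 5-hydroxy-4-propyl-7-[(triisopropylsilyl)oxy]-2H-chromen-2-one
Conditions: i-Pr3SiCl (1.05 equiv), imidazole, DMF, 0 °C
Reagents that add atoms: triisopropylsilyl chloride, CC(C)[Si](Cl)(C(C)C)C(C)C
Why: Selective silylation, since the 7-hydroxyl is the more acidic phenol (para-conjugated to the pyranone carbonyl) and is unhindered, whereas the 5-hydroxyl is shielded by the peri propyl group, so the bulky silyl chloride should react at O7 only.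

Step 3
Reactants: 4 5-hydroxy-4-propyl-7-[(triisopropylsilyl)oxy]-2H-chromen-2-one
Product: 5 5-(allyloxy)-4-propyl-7-[(triisopropylsilyl)oxy]-2H-chromen-2-one
Conditions: allyl bromide, K2CO3, dry acetone, 55 °C
Reagents that add atoms: allyl bromide, C=CCBr
Why: Williamson etherification of the one remaining phenol with a reactive allylic halide under anhydrous carbonate conditions that an aryl triisopropylsilyl ether should tolerate.

Step 4
Reactants: 5 5-(allyloxy)-4-propyl-7-[(triisopropylsilyl)oxy]-2H-chromen-2-one
Product: 6 6-allyl-5-hydroxy-4-propyl-7-[(triisopropylsilyl)oxy]-2H-chromen-2-one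
Conditions: PhNEt2, 190 °C, argon
Reagents that add atoms: none
Why: Aromatic Claisen rearrangement, in which the [3,3] shift from O5 can only end productively at C6 because the other ortho carbon (C4a) is quaternary, so tautomerisation places the allyl group between O5 and O7.

Step 5
Reactants: 6 6-allyl-5-hydroxy-4-propyl-7-[(triisopropylsilyl)oxy]-2H-chromen-2-one
Product: 7 6-allyl-5-methoxy-4-propyl-7-[(triisopropylsilyl)oxy]-2H-chromen-2-one
Conditions: MeI, K2CO3, dry acetone, 55 °C
Reagents that add atoms: iodomethane, CI
Why: Williamson O-methylation of the only free phenol, where the small electrophile should still reach the flanked 5-oxygen.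

Step 6
Reactants: 7 6-allyl-5-methoxy-4-propyl-7-[(triisopropylsilyl)oxy]-2H-chromen-2-one
Product: 9 (R)-6-allyl-7-hydroxy-5-methoxy-4-propylchroman-2-one, via silyl ether lactone 8 (not isolated)
Conditions: Cu(OAc)2·H2O (5 mol%), (S)-DTBM-SEGPHOS (5.5 mol%), HSiMe(OEt)2 (1.5 equiv), t-BuOH (1.5 equiv), toluene, 0 °C to rt; then Bu4NF, AcOH, THF, 0 °C
Reagents that add atoms: none
Why: Asymmetric conjugate (1,4-) reduction with a ligated CuH catalyst, known for coumarins and beta,beta-disubstituted unsaturated esters, in which the chiral bisphosphine directs hydride to one face of C4 and so sets the (R) benzylic stereocentre, the isolated allyl group should not be hydrocuprated at this temperature, limited silane guards against lactol formation, and buffered fluoride then cleaves the aryl silyl ether in the same flask.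

Step 7
Reactants: 9 (R)-6-allyl-7-hydroxy-5-methoxy-4-propylchroman-2-one
Product: 10 (R)-6-allyl-7-hydroxy-5-methoxy-2-oxo-4-propylchromane-8-carbaldehyde
Conditions: Cl2CHOMe, TiCl4, CH2Cl2, −20 to 0 °C; then cold 1 M HCl
Reagents that add atoms: dichloromethyl methyl ether, COC(Cl)Cl; water, O
Why: Rieche formylation, in which the titanium phenoxide directs the electrophile to the ortho position and C8 is in any case the only unsubstituted ring carbon, so the aldehyde is placed between O7 and the lactone oxygen without a regiochemical choice.

Step 8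
Reactants: 10 (R)-6-allyl-7-hydroxy-5-methoxy-2-oxo-4-propylchromane-8-carbaldehyde
Product: 11 (R)-7-hydroxy-5-methoxy-6-(3-methylbut-2-en-1-yl)-2-oxo-4-propylchromane-8-carbaldehyde
Conditions: 2-methylbut-2-ene (large excess), second-generation Grubbs catalyst RuCl2(=CHPh)(PCy3)(H2IMes) (5 mol%), CH2Cl2, 40 °C, sealed tube
Reagents that add atoms: 2-methylbut-2-ene, CC=C(C)C
Why: Olefin cross-metathesis of the terminal allyl group with excess 2-methylbut-2-ene, a standard way to turn an aryl allyl group into a prenyl group with loss of propene, which tolerates phenols, aldehydes and esters.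

Step 9
Reactants: 11 (R)-7-hydroxy-5-methoxy-6-(3-methylbut-2-en-1-yl)-2-oxo-4-propylchromane-8-carbaldehyde, 12 (R)-but-3-en-2-ol
Product: 13 (R)-7-[(S)-but-3-en-2-yloxy]-5-methoxy-6-(3-methylbut-2-en-1-yl)-2-oxo-4-propylchromane-8-carbaldehyde
Conditions: PPh3, diisopropyl azodicarboxylate, THF, 0 °C to rt
Reagents that add atoms: none
Why: Mitsunobu etherification, in which the acidic aldehyde-chelated phenol displaces the oxyphosphonium derivative of the secondary allylic alcohol by SN2 with inversion, turning the (R) carbinol into the (S) aryl ether stereocentre.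

Step 10
Reactants: 13 (R)-7-[(S)-but-3-en-2-yloxy]-5-methoxy-6-(3-methylbut-2-en-1-yl)-2-oxo-4-propylchromane-8-carbaldehyde
Product: 15 (4R,8S,9S)-5-methoxy-8,9-dimethyl-6-(3-methylbut-2-en-1-yl)-4-propyl-3,4,8,9-tetrahydro-2H,10H-pyrano[2,3-f]chromene-2,10-dione, via cis C9 epimer 14 (not isolated)
Conditions: 2-mesityl-6,7-dihydro-5H-pyrrolo[2,1-c][1,2,4]triazol-2-ium chloride (20 mol%), DBU (25 mol%), dry degassed 1,4-dioxane, 90 °C, held until the C9 epimers have converged
Reagents that add atoms: none
Why: The carbene released from the triazolium salt by DBU adds to the C8 aldehyde and proton transfer gives a nucleophilic hydroxy-enamine; its carbon bonds to the internal alkene carbon while its O–H proton passes to the terminal carbon through a concerted Conia-ene-like transition state, after which the carbene is expelled and the ketone (C10 here, C4 of ring C) appears. The closest known reaction is the carbene-catalysed intramolecular hydroacylation of unactivated alkenes in 2-(allyloxy)benzaldehydes, which gives 3-methylchroman-4-ones. The one ring formed, ring C, closes in 6-exo-trig mode. The ether stereocentre (C8 here, C2 of ring C) is carried in unchanged from 13, and the new centre (C9 here, C3 of ring C) is alpha to the ketone, so the small excess of DBU should equilibrate any cis epimer 14 to the diequatorial trans isomer under control of the fixed neighbour. The step needs exo closure to the branched ketone rather than seven-membered endo closure, which the cyclic transition state secures because the proton can only reach the terminal CH2, and it needs the aldehyde to win over the aryl lactone for the carbene, which is helped because any acyl azolium formed from the lactone recloses on its own tethered phenoxide. Claisen rearrangement of the ether is unproductive because both ortho carbons and the para carbon are substituted, and keeping the base catalytic limits enolate-driven opening of ring C that would endanger the ether stereocentre.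

Step 11
Reactants: 15 (4R,8S,9S)-5-methoxy-8,9-dimethyl-6-(3-methylbut-2-en-1-yl)-4-propyl-3,4,8,9-tetrahydro-2H,10H-pyrano[2,3-f]chromene-2,10-dione
Product: 16 (3R)-3-[(2S,3S)-5-hydroxy-7-methoxy-2,3-dimethyl-8-(3-methylbut-2-en-1-yl)-4-oxo-3,4-dihydro-2H-chromen-6-yl]hexanoic acid (CNP0233409.1)
Conditions: LiOH·H2O (3 equiv), THF/H2O, 0 °C; then 1 M HCl to pH 3 at 0 °C
Reagents that add atoms: lithium hydroxide (hydroxide oxygen), [Li+].[OH-]
Why: Saponification of the aryl ester (lactone) is fast at 0 °C and frees the carboxylic acid and the C5 phenol, which is then held by a hydrogen bond to the C4 ketone, while short cold exposure and mild acidification should leave C2 and C3 of ring C untouched and avoid relactonisation.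

**Compound list**

1 | phloroglucinol (benzene-1,3,5-triol) | Oc1cc(O)cc(O)c1 | starting material
2 | ethyl 3-oxohexanoate | CCCC(=O)CC(=O)OCC | starting material
3 | 5,7-dihydroxy-4-propyl-2H-chromen-2-one | CCCC1=CC(=O)Oc2cc(O)cc(O)c12 | intermediate
4 | 5-hydroxy-4-propyl-7-[(triisopropylsilyl)oxy]-2H-chromen-2-one | CCCC1=CC(=O)Oc2cc(O[Si](C(C)C)(C(C)C)C(C)C)cc(O)c12 | intermediate
5 | 5-(allyloxy)-4-propyl-7-[(triisopropylsilyl)oxy]-2H-chromen-2-one | CCCC1=CC(=O)Oc2cc(O[Si](C(C)C)(C(C)C)C(C)C)cc(OCC=C)c12 | intermediate
6 | 6-allyl-5-hydroxy-4-propyl-7-[(triisopropylsilyl)oxy]-2H-chromen-2-one | CCCC1=CC(=O)Oc2cc(O[Si](C(C)C)(C(C)C)C(C)C)c(CC=C)c(O)c12 | intermediate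
7 | 6-allyl-5-methoxy-4-propyl-7-[(triisopropylsilyl)oxy]-2H-chromen-2-one | CCCC1=CC(=O)Oc2cc(O[Si](C(C)C)(C(C)C)C(C)C)c(CC=C)c(OC)c12 | intermediate
8 | (R)-6-allyl-5-methoxy-4-propyl-7-[(triisopropylsilyl)oxy]chroman-2-one | CCC[C@@H]1CC(=O)Oc2cc(O[Si](C(C)C)(C(C)C)C(C)C)c(CC=C)c(OC)c21 | intermediate (not isolated)
9 | (R)-6-allyl-7-hydroxy-5-methoxy-4-propylchroman-2-one | CCC[C@@H]1CC(=O)Oc2cc(O)c(CC=C)c(OC)c21 | intermediate
10 | (R)-6-allyl-7-hydroxy-5-methoxy-2-oxo-4-propylchromane-8-carbaldehyde | CCC[C@@H]1CC(=O)Oc2c(C=O)c(O)c(CC=C)c(OC)c21 | intermediate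
11 | (R)-7-hydroxy-5-methoxy-6-(3-methylbut-2-en-1-yl)-2-oxo-4-propylchromane-8-carbaldehyde | CCC[C@@H]1CC(=O)Oc2c(C=O)c(O)c(CC=C(C)C)c(OC)c21 | intermediate
12 | (R)-but-3-en-2-ol | C[C@@H](O)C=C | starting material
13 | (R)-7-[(S)-but-3-en-2-yloxy]-5-methoxy-6-(3-methylbut-2-en-1-yl)-2-oxo-4-propylchromane-8-carbaldehyde (key-step precursor) | CCC[C@@H]1CC(=O)Oc2c1c(OC)c(CC=C(C)C)c(O[C@@H](C)C=C)c2C=O | intermediate
14 | (4R,8S,9R)-5-methoxy-8,9-dimethyl-6-(3-methylbut-2-en-1-yl)-4-propyl-3,4,8,9-tetrahydro-2H,10H-pyrano[2,3-f]chromene-2,10-dione (cis epimer) | CCC[C@@H]1CC(=O)Oc2c1c(OC)c(CC=C(C)C)c1O[C@@H](C)[C@@H](C)C(=O)c21 | intermediate (not isolated)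
15 | (4R,8S,9S)-5-methoxy-8,9-dimethyl-6-(3-methylbut-2-en-1-yl)-4-propyl-3,4,8,9-tetrahydro-2H,10H-pyrano[2,3-f]chromene-2,10-dione (lactone of the target) | CCC[C@@H]1CC(=O)Oc2c1c(OC)c(CC=C(C)C)c1O[C@@H](C)[C@H](C)C(=O)c21 | intermediate
16 | (3R)-3-[(2S,3S)-5-hydroxy-7-methoxy-2,3-dimethyl-8-(3-methylbut-2-en-1-yl)-4-oxo-3,4-dihydro-2H-chromen-6-yl]hexanoic acid | CCC[C@H](CC(=O)O)c1c(O)c2c(c(CC=C(C)C)c1OC)O[C@@H](C)[C@H](C)C2=O | target

**Step count and risks**

Total: 11 steps. Longest linear sequence: 11 steps, from phloroglucinol (1) to 16.

Steps most likely to fail: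

1. Step 10 (carbene hydroacylation). Carbene addition to the aldehyde may be slow because both ortho positions carry oxygen substituents, which would leave room for aldehyde oxidation or lactone acyl transfer to the catalyst. Enolate-driven opening and reclosure of ring C (retro-oxa-Michael) under base could erode the ether stereocentre. Fallback: the C3–C4 bond would be made by acyl radical cyclisation under neutral conditions, setting out from 13. Chlorite oxidation (NaClO2, NaH2PO4, 2-methylbut-2-ene, t-BuOH/H2O) should give (4R)-7-[(2S)-but-3-en-2-yloxy]-5-methoxy-6-(3-methylbut-2-en-1-yl)-2-oxo-4-propylchromane-8-carboxylic acid F1. PhSeSePh and PBu3 in CH2Cl2 should convert it into the Se-phenyl selenoester F2. Slow addition of Bu3SnH with AIBN in benzene at 80 °C should generate the aroyl radical, which closes 6-exo onto the internal alkene carbon, and brief treatment with Et3N should equilibrate any 14 to the trans isomer. The route is rejoined at 15.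

2. Step 6 (asymmetric CuH reduction). Hydride transfer to C4 may be sluggish, or facial discrimination poor, because C4 is flanked by the peri methoxy group; prolonged reaction could also reduce the aryl lactone further to the lactol. Fallback: resolution instead of asymmetric catalysis, setting out from 7. The same reduction with an achiral ligand (Cu(OAc)2·H2O, 1,2-bis(diphenylphosphino)benzene, HSiMe(OEt)2, t-BuOH) should give the racemic silyl ether lactone F3, and buffered Bu4NF the racemic 6-allyl-7-hydroxy-5-methoxy-4-propylchroman-2-one F4. This is separated by preparative chromatography on a cellulose tris(3,5-dimethylphenylcarbamate) stationary phase; the unwanted (S)-6-allyl-7-hydroxy-5-methoxy-4-propylchroman-2-one F5 is set aside and the (R)-enantiomer rejoins the route at 9.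

3. Step 9 (Mitsunobu etherification). The doubly ortho-substituted, hydrogen-bonded phenol may react slowly, and the activated allylic alcohol may ionise or be attacked in SN2' fashion, giving the linear but-2-enyl ether or lowering the enantiomeric purity of the ether centre. Fallback: catalyst-controlled construction of the same stereocentre, setting out from 11. Palladium-catalysed asymmetric allylic O-alkylation with (E)-but-2-enyl methyl carbonate, Pd2(dba)3·CHCl3 (a zerovalent palladium source) and N,N'-(cyclohexane-1,2-diyl)bis[2-(diphenylphosphanyl)benzamide] in CH2Cl2 at rt, should let the phenoxide attack the more substituted end of the 1-methylallyl palladium complex, with the ligand antipode chosen to give the (S) ether. The route is rejoined at 13 with no new isolable compound (F0).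

**Further compounds**

F1 | step 10 | (4R)-7-[(2S)-but-3-en-2-yloxy]-5-methoxy-6-(3-methylbut-2-en-1-yl)-2-oxo-4-propylchromane-8-carboxylic acid | CCC[C@@H]1CC(=O)Oc2c1c(OC)c(CC=C(C)C)c(O[C@@H](C)C=C)c2C(=O)O
F2 | step 10 | Se-phenyl (4R)-7-[(2S)-but-3-en-2-yloxy]-5-methoxy-6-(3-methylbut-2-en-1-yl)-2-oxo-4-propylchromane-8-carboselenoate | CCC[C@@H]1CC(=O)Oc2c1c(OC)c(CC=C(C)C)c(O[C@@H](C)C=C)c2C(=O)[Se]c1ccccc1
F3 | step 6 | racemic 6-allyl-5-methoxy-4-propyl-7-[(triisopropylsilyl)oxy]chroman-2-one | CCCC1CC(=O)Oc2cc(O[Si](C(C)C)(C(C)C)C(C)C)c(CC=C)c(OC)c21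
F4 | step 6 | racemic 6-allyl-7-hydroxy-5-methoxy-4-propylchroman-2-one | CCCC1CC(=O)Oc2cc(O)c(CC=C)c(OC)c21
F5 | step 6 | (S)-6-allyl-7-hydroxy-5-methoxy-4-propylchroman-2-one | CCC[C@H]1CC(=O)Oc2cc(O)c(CC=C)c(OC)c21
F0 | step 9 | none | none
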